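**Assumption (remark on the chemistry):** both rings are numbered from the carboxyl-bearing carbon as C1; ring A is the acyl half and ring B the acid half. Boronic acid 8 is assumed to react equally well as the free acid or as its boroxine. The connectivity of 8, 12 and 13 was checked atom by atom against the target (12, C20H24O4; 8, C17H27BO5; 13, C37H48O7; target, C26H34O7), and no structural correction was needed.

## Structural features

4-O-Demethylplanaic acid is an achiral depside. It consists of two benzene rings, each a 2-methoxy-6-pentylbenzoyl unit, joined by one ester whose carbonyl carbon is the C1 carboxyl carbon of ring A and whose oxygen sits on C4 of ring B. Ring A carries a free hydroxyl at C4 and ring B the free carboxylic acid at C1. There are no stereocenters, so none stand next to each other and no configuration has to be set. The fragile groups are the aryl ester (cleaved or transesterified by hydroxide, alkoxides and amines), the electron-rich benzoic acid (prone to decarboxylation on heating or in strong acid) and the phenol (a competing nucleophile). The real difficulty is steric and positional. Both carbonyl carbons lie between a methoxy and a pentyl group, so acyl substitution at them is slow, and each ring needs an oxygen at C4, a position that the ortho/para-directing methoxy and alkyl groups do not open to electrophiles. The key step uses two features together: the carboxylate oxygens of ring A point away from the ortho groups and stay free to bond, and C4 of ring B is the only ring carbon flanked by two C–H positions (C3 and C5), so boron can be placed there by sterically governed C–H borylation and then exchanged for the carboxylate oxygen on copper.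

## Logic of the disconnections

15 back to 13 through 14: the O–benzyl bond on the C4 oxygen of ring A and the O–tert-butyl bond of the ring B ester are cut. A free phenol and a second free carboxyl would both compete as oxygen nucleophiles in the coupling, so each partner must show copper only one reactive group. Nothing is gained in skeleton, but the coupling becomes unambiguous. The forward steps must remove both groups without touching the depside carbonyl, which points to alkyl–oxygen acidolysis and neutral hydrogenolysis.

13 back to 12 and 8: the bond between the ester oxygen and C4 of ring B is cut, not the acyl C–O bond. The acyl carbon of ring A is shielded by its two ortho groups, whereas the carboxylate oxygen and C4 of ring B are both unhindered. The target falls into two rings of nearly identical substitution. The forward step must transfer a carboxylate to an aryl–copper species faster than the C–B bond is protonated or hydroxylated.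

12 back to 7 through 11 and 9: the benzyl–oxygen bond is cut, the C4–O bond is traced back to a C4–B bond, and the free acid is traced back to its tert-butyl ester. Oxidation of a C–B bond gives the phenol exactly at C4 with no isomer problem. The ester must later be removed without attack at the hindered carbonyl and without loss of the benzyl group.

8 back to 7: only the two B–O bonds of the diol ester are cut. A free boronic acid transmetalates to copper more readily than its hindered diol ester. The boron must be unmasked without oxidising the C–B bond or cleaving the ester. Because 12 and 8 both come from 7, one intermediate serves both halves of the molecule.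

7 back to 5 and 6: the C4–B bond is cut. C4–H is the only aromatic C–H of 5 without a neighbouring substituent, so no pre-oxygenated resorcinol building block is needed. The borylation must distinguish C4–H from C3–H, which has only the small methoxy group as neighbour, and from C5–H.

5 back to 4: the oxygen–tert-butyl bond is cut. This ester forms and cleaves at the alkyl–oxygen bond, the only mode that the hindered carbonyl allows easily, and it withstands the basic and oxidising steps in between. The forward step must therefore be an O-alkylation of the acid, not an acyl substitution.

4 back to 1 and 2: the bond between the benzylic carbon and the second carbon of the pentyl chain is cut. The ortho-methyl group of 1 is acidified by the adjacent carboxylate, and the cut leads to two commercial compounds. The forward step needs clean dianion formation and alkylation at carbon only.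

## Other disconnections considered

Alternative 1: Ring B itself is taken apart at C1–C6 and C2–C3. In the forward direction dibenzyl malonate A1 would add to (E)-non-3-en-2-one A2 in a Michael reaction. The methyl ketone enolate of the adduct would then close onto one ester by intramolecular Claisen condensation to give the enolised cyclohexane-1,3-dione A3, benzyl trans-2-hydroxy-4-oxo-6-pentylcyclohex-2-ene-1-carboxylate, as a racemate whose two stereocenters vanish on aromatisation. A3 would then have to be O-acylated at the C4 oxygen with an activated form of 12, dehydrogenated to the arene, methylated at the C2 hydroxyl and hydrogenolysed.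
- In favour: cheap acyclic materials, a long-established base-mediated annulation, and no boron or iridium. Both benzyl groups would fall in one hydrogenolysis, one deprotection fewer than in the chosen plan, so on the end game this alternative is the better.
- Against: the depside bond is made by acyl substitution at the ring A carbonyl carbon, exactly the centre that the ortho groups shield. A3 is an ambident nucleophile (two enol oxygens and C3), so the site of acylation is not secured by structure. The dehydrogenation, with a halogen or quinone oxidant, must spare an enol ester and the electron-rich ring A. The hydrogen-bonded C2 hydroxyl must be methylated late, under base, next to an aryl ester.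
- Comparison: 12 still needs its own six steps, so the count is about eleven operations against ten, and the intermediate common to both halves is lost. Mechanistically the alternative replaces one copper step of moderate uncertainty with three steps of uncertain selectivity. On stereochemistry the plans are equal, since neither leaves a stereocenter in the product.

Alternative 2: Ring A is cut at C1–C2 and C5–C6, so the ester exists before ring A does. Ring B phenol A4 (benzyl 4-hydroxy-2-methoxy-6-pentylbenzoate) would be esterified to the aryl oct-2-ynoate A5. In the key step A5 would undergo a [4+2] cycloaddition with the electron-rich diene A6, 1,1-dimethoxy-3-(trimethylsilyloxy)buta-1,3-diene. Loss of one methoxy group as the alcohol and of the silyl group on work-up would give A7 with ring A aromatic.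
- In favour: the ester is formed on an unhindered alkynoyl carbonyl, so the steric problem never arises; in avoiding hindered acyl substitution this is the equal of the chosen plan. The polarisation of diene and ynoate places OMe at C2 and OH at C4 of ring A without any protecting group on ring A. Only one hydrogenolysis separates A7 from the target, so the end game is shorter, a point on which it is the better.
- Against: ynoates with an alkyl group on the β-carbon are sluggish dienophiles and need heat, at which the ketene-acetal diene can decompose or attack the activated aryl ester. A6 is moisture-sensitive. A4 cannot be reached by the borylation chemistry of the chosen plan in the same way, because a benzyl ester offers unhindered C–H bonds of its own to the iridium catalyst, so A4 needs a separate and probably longer preparation.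
- Comparison: both plans fix the substitution pattern by construction. The cycloaddition has predictable regiochemistry but a doubtful rate, whereas the copper coupling has an acceptable rate but doubtful chemoselectivity. From the coupling partners onward the counts are equal (three steps each); overall the alternative is at best equal, depending on the route to A4.

Alternative 3: The acyl C–O bond of the depside and the C1–C6 bond of ring A are cut. Heating the diketo-dioxinone A8 would trigger a retro-[4+2] fragmentation that expels the ketone part of the acetal and releases the acylketene A9. Phenol A4 would add to A9 to give the aryl 3,5,7-trioxododecanoate A10. Aldol addition of C2 to the C7 ketone, followed by dehydration and enolisation, would give A11 with ring A as a 2,4-dihydroxy-6-pentylbenzoate.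
- In favour: the ester arises by addition to a ketene, which is not hindered, so on this point it equals the chosen plan. The conditions are neutral and thermal, ring A needs no protecting group, and one operation forms the ester bond, a C–C bond and a ring. In bond-forming economy of the key step it is the better.
- Against: A11 has two free hydroxyls on ring A, and the target needs the methyl group on the C2 oxygen, the hydrogen-bonded and less reactive one. That forces benzylation of the C4 oxygen, methylation and hydrogenolysis after the key step. A10 has competing cyclisation modes, among them lactonisation to a 4-hydroxy-2-pyrone with expulsion of the ring B phenoxide, which would destroy the depside link. A8 needs about three steps of its own, and A4 is needed as in alternative 2.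
- Comparison: the chosen plan carries the ring A methoxy group from the starting material and brings the hydroxyl in through boron, so no late differentiation of two phenols is needed. The cascade is elegant, but its selectivity among cyclisation modes rests on conditions, not on structure. The step count would be clearly higher, roughly thirteen against ten.

Key step: step 8

## Route

Step 1
Reactants: 1 2-methoxy-6-methylbenzoic acid; 2 1-iodobutane
Product: 4 2-methoxy-6-pentylbenzoic acid, via lithium 2-(lithiomethyl)-6-methoxybenzoate 3 (not isolated)
Conditions: LiN(iPr)2 (2.2 equiv, commercial solution), THF, −78 → 0 °C; then 2 (1.2 equiv), −78 °C → rt; aq. HCl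
Reagents that add atoms: none
Why: Lateral lithiation: the first equivalent of amide base forms the carboxylate and the second removes a proton from the ortho-methyl group, which the neighbouring carboxylate acidifies and stabilises as dianion 3. The benzylic carbanion is far more nucleophilic than the carboxylate and is alkylated by the primary iodide in an SN2 reaction, extending methyl to pentyl; no stereocenter is formed.

Step 2
Reactants: 4 2-methoxy-6-pentylbenzoic acid
Product: 5 tert-butyl 2-methoxy-6-pentylbenzoate
Conditions: Cl3CC(=NH)OtBu (2 equiv), BF3·OEt2 (cat.), CH2Cl2/cyclohexane, rt
Reagents that add atoms: tert-butyl 2,2,2-trichloroacetimidate, CC(C)(C)OC(=N)C(Cl)(Cl)Cl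
Why: Acid-catalysed O-alkylation of the carboxylic acid by the activated imidate (tert-butyl transfer, driven by formation of the amide) makes the new bond at the carboxyl oxygen. The two ortho groups that block acyl substitution therefore do not interfere.

Step 3
Reactants: 5 tert-butyl 2-methoxy-6-pentylbenzoate; 6 bis(pinacolato)diboron
Product: 7 tert-butyl 2-methoxy-6-pentyl-4-(4,4,5,5-tetramethyl-1,3,2-dioxaborolan-2-yl)benzoate
Conditions: [Ir(OMe)(cod)]2 (1.5 mol %), dtbpy (3 mol %), 6 (1.0 equiv), cyclohexane, 80 °C, N2
Reagents that add atoms: none
Why: Iridium-catalysed aromatic C–H borylation is governed by sterics and avoids C–H bonds next to a substituent. Of C3–H (beside OMe), C5–H (beside pentyl) and C4–H, only C4–H has two hydrogen neighbours and should react; both positions ortho to the ester are blocked, so no ester-directed borylation is possible. After the first borylation every remaining C–H is flanked by two substituents, so diborylation is not expected.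

Step 4
Reactants: 7 tert-butyl 2-methoxy-6-pentyl-4-(4,4,5,5-tetramethyl-1,3,2-dioxaborolan-2-yl)benzoate
Product: 8 [4-(tert-butoxycarbonyl)-3-methoxy-5-pentylphenyl]boronic acid
Conditions: NaIO4 (3 equiv), NH4OAc (3 equiv), acetone/H2O, rt
Reagents that add atoms: water, O
Why: Hydrolysis of the boronic ester is an equilibrium in aqueous acetone. Periodate cleaves the released 1,2-diol (glycol cleavage) and so pulls it to the boronic acid, while the buffered, near-neutral medium leaves the tert-butyl ester and the C–B bond intact.

Step 5
Reactants: 7 tert-butyl 2-methoxy-6-pentyl-4-(4,4,5,5-tetramethyl-1,3,2-dioxaborolan-2-yl)benzoate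
Product: 9 tert-butyl 4-hydroxy-2-methoxy-6-pentylbenzoate
Conditions: 30% aq. H2O2, NaOH (1 equiv), THF, 0 °C → rt
Reagents that add atoms: hydrogen peroxide, OO
Why: Oxidation of an arylboronate: hydroperoxide adds to boron, the aryl group migrates from boron to oxygen, and the borate ester is hydrolysed, so the hydroxyl appears exactly where boron was (C4). The hindered tert-butyl ester does not react with cold dilute hydroxide.

Step 6
Reactants: 9 tert-butyl 4-hydroxy-2-methoxy-6-pentylbenzoate; 10 benzyl bromide
Product: 11 tert-butyl 4-(benzyloxy)-2-methoxy-6-pentylbenzoate
Conditions: 10 (1.1 equiv), K2CO3, DMF, rt
Reagents that add atoms: none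
Why: Williamson ether synthesis: the C4 phenol is the only acidic site and has two hydrogen neighbours, so its phenoxide is benzylated cleanly by SN2 substitution.

Step 7
Reactants: 11 tert-butyl 4-(benzyloxy)-2-methoxy-6-pentylbenzoate
Product: 12 4-(benzyloxy)-2-methoxy-6-pentylbenzoic acid
Conditions: TFA/CH2Cl2 (1:4), 0 °C → rt, short reaction time
Reagents that add atoms: none
Why: Acidolysis of a tert-butyl ester proceeds by alkyl–oxygen cleavage with loss of the tert-butyl cation as the alkene, so it does not depend on access to the hindered carbonyl. An aryl benzyl ether withstands brief exposure to cold, dilute trifluoroacetic acid.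

Step 8
Reactants: 12 4-(benzyloxy)-2-methoxy-6-pentylbenzoic acid; 8 [4-(tert-butoxycarbonyl)-3-methoxy-5-pentylphenyl]boronic acid
Product: 13 tert-butyl 4-{[4-(benzyloxy)-2-methoxy-6-pentylbenzoyl]oxy}-2-methoxy-6-pentylbenzoate
Conditions: Cu(OTf)2 (40 mol %), urea (1 equiv), 8 (2 equiv), 4 Å MS, EtOAc, 60 °C, dry air
Reagents that add atoms: none
Why: Transmetalation moves the C4 aryl group of 8 from boron to divalent copper, and the carboxylate of 12 binds to the same metal centre through oxygen. Oxidation of this species by a second divalent copper centre, with air as terminal oxidant, gives a trivalent copper aryl carboxylate; C–O reductive elimination then releases aryl ester 13 and monovalent copper, which air returns to the divalent state. The closest known reaction type is the Chan–Lam oxidative coupling of arylboronic acids with O–H nucleophiles, in its variant with carboxylic acids that gives aryl esters. No ring is closed and no stereocenter is formed. The new bond is made at the carboxylate oxygen, one atom removed from the shielded carbonyl carbon, and at a boron-bearing carbon with two ortho hydrogens, so neither partner is hindered at the reacting atom. The step needs chemoselectivity for carboxylate transfer over protodeboronation, hydroxylation of 8 and biaryl homocoupling; the non-nucleophilic triflate counter-ion (no competing carboxylate on copper), molecular sieves with dry air, and an excess of 8 are meant to secure it. Site selectivity needs no control here because it is carried by the C–B bond placed at C4 in step 3; urea acts as a neutral ligand and mild base that buffers triflic acid and so protects the tert-butyl ester, and the benzyl ether offers copper no O–H group.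

Step 9
Reactants: 13 tert-butyl 4-{[4-(benzyloxy)-2-methoxy-6-pentylbenzoyl]oxy}-2-methoxy-6-pentylbenzoate
Product: 14 4-{[4-(benzyloxy)-2-methoxy-6-pentylbenzoyl]oxy}-2-methoxy-6-pentylbenzoic acid
Conditions: TFA/CH2Cl2 (1:4), 0 °C → rt, short reaction time
Reagents that add atoms: none
Why: The same alkyl–oxygen acidolysis as in step 7 frees the ring B acid. The depside ester has no alkyl–oxygen bond that can ionise and its carbonyl is shielded, so it should survive.

Step 10
Reactants: 14 4-{[4-(benzyloxy)-2-methoxy-6-pentylbenzoyl]oxy}-2-methoxy-6-pentylbenzoic acid
Product: 15 4-O-demethylplanaic acid (4-[(4-hydroxy-2-methoxy-6-pentylbenzoyl)oxy]-2-methoxy-6-pentylbenzoic acid)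
Conditions: H2 (1 atm), 10% Pd/C, EtOAc, rt
Reagents that add atoms: none
Why: Catalytic hydrogenolysis of the benzyl aryl ether over Pd/C is neutral and touches neither the aryl ester, the free acid nor the methyl ethers; toluene, the only other product, is volatile.

## Compound list

1 | 2-methoxy-6-methylbenzoic acid | Cc1cccc(OC)c1C(=O)O | starting material
2 | 1-iodobutane | CCCCI | starting material
3 | lithium 2-(lithiomethyl)-6-methoxybenzoate (dianion) | [Li+].[Li+].[CH2-]c1cccc(OC)c1C(=O)[O-] | intermediate (not isolated)
4 | 2-methoxy-6-pentylbenzoic acid | CCCCCc1cccc(OC)c1C(=O)O | intermediate
5 | tert-butyl 2-methoxy-6-pentylbenzoate | CCCCCc1cccc(OC)c1C(=O)OC(C)(C)C | intermediate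
6 | bis(pinacolato)diboron | CC1(C)OB(OC1(C)C)B1OC(C)(C)C(C)(C)O1 | starting material
7 | tert-butyl 2-methoxy-6-pentyl-4-(4,4,5,5-tetramethyl-1,3,2-dioxaborolan-2-yl)benzoate | CCCCCc1cc(B2OC(C)(C)C(C)(C)O2)cc(OC)c1C(=O)OC(C)(C)C | intermediate
8 | [4-(tert-butoxycarbonyl)-3-methoxy-5-pentylphenyl]boronic acid | CCCCCc1cc(B(O)O)cc(OC)c1C(=O)OC(C)(C)C | intermediate
9 | tert-butyl 4-hydroxy-2-methoxy-6-pentylbenzoate | CCCCCc1cc(O)cc(OC)c1C(=O)OC(C)(C)C | intermediate
10 | benzyl bromide | BrCc1ccccc1 | starting material
11 | tert-butyl 4-(benzyloxy)-2-methoxy-6-pentylbenzoate | CCCCCc1cc(OCc2ccccc2)cc(OC)c1C(=O)OC(C)(C)C | intermediate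
12 | 4-(benzyloxy)-2-methoxy-6-pentylbenzoic acid | CCCCCc1cc(OCc2ccccc2)cc(OC)c1C(=O)O | intermediate
13 | tert-butyl 4-{[4-(benzyloxy)-2-methoxy-6-pentylbenzoyl]oxy}-2-methoxy-6-pentylbenzoate | CCCCCc1cc(OC(=O)c2c(CCCCC)cc(OCc3ccccc3)cc2OC)cc(OC)c1C(=O)OC(C)(C)C | intermediate
14 | 4-{[4-(benzyloxy)-2-methoxy-6-pentylbenzoyl]oxy}-2-methoxy-6-pentylbenzoic acid | CCCCCc1cc(OC(=O)c2c(CCCCC)cc(OCc3ccccc3)cc2OC)cc(OC)c1C(=O)O | intermediate
15 | 4-O-demethylplanaic acid | CCCCCc1cc(OC(=O)c2c(CCCCC)cc(O)cc2OC)cc(OC)c1C(=O)O | target

## Step count and risk assessment

Total step count: 10. Longest linear sequence: 9 steps (steps 1, 2, 3, 5, 6, 7, 8, 9, 10); the ring B branch (steps 1, 2, 3, 4) joins at step 8.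

**Step 8 (key step).** The most likely failure is loss of the aryl–boron bond before the carboxylate is transferred, through protodeboronation, hydroxylation by adventitious water or homocoupling. This would be aggravated if the twisted, electron-rich carboxylate binds copper slowly. A second risk is loss of the tert-butyl group under the Lewis-acidic copper triflate. The fallback forms the same ester from the acyl side with known chemistry. It sets out from 12, which with (COCl)2 and catalytic DMF in CH2Cl2 should give 4-(benzyloxy)-2-methoxy-6-pentylbenzoyl chloride F1. F1 is added to the sodium phenoxide of 9 (NaH, THF, 0 °C to rt); this acylation of a small, strongly nucleophilic phenoxide by a 2,6-disubstituted aroyl chloride returns to the route at 13. Phenol 9 is already an intermediate, so the fallback costs one extra operation and makes step 4 unnecessary.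

**Step 4.** The hydrolysis equilibrium may stall, or the C–B bond may be lost by ipso-oxidation or by protodeboronation during isolation. Partial dehydration to the boroxine would also blur the stoichiometry of step 8. The fallback goes through a crystalline boron ate salt instead of direct hydrolysis. From 7, KHF2 in MeOH/H2O should give potassium [4-(tert-butoxycarbonyl)-3-methoxy-5-pentylphenyl]trifluoroborate F2, purified by precipitation. LiOH in MeCN/H2O then hydrolyses the B–F bonds and returns to the route at 8.

**Step 7.** The main risk is acid-induced loss of the benzyl group or its migration onto the electron-rich ring. Capture of the tert-butyl cation by that ring and, on long exposure, protodecarboxylation of the electron-rich acid by ipso-protonation are secondary risks, limited by low temperature and short contact time. The fallback reverses ester cleavage and benzylation so that the benzyl ether never meets strong acid. From 9, TFA/CH2Cl2 at 0 °C should give 4-hydroxy-2-methoxy-6-pentylbenzoic acid F3. Its dianion (KOH, 2.2 equiv, aq. EtOH) is alkylated with one equivalent of 10 at the more nucleophilic phenoxide oxygen, a Williamson etherification of a hydroxybenzoate dianion, and acidification with HCl returns to the route at 12.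

**Step 9.** The same acid-induced processes as in step 7 threaten the most valuable intermediate: loss or migration of the benzyl group and decarboxylation of the liberated ring B acid. The fallback inverts the end game. From 13, hydrogenolysis first (H2, Pd/C, EtOAc) should give tert-butyl 4-[(4-hydroxy-2-methoxy-6-pentylbenzoyl)oxy]-2-methoxy-6-pentylbenzoate F4, which has no benzyl group left to migrate. Brief treatment with TFA/CH2Cl2 at 0 °C then cleaves the tert-butyl ester and the sequence ends at 15.

## Further compounds

F1 | step 8 | 4-(benzyloxy)-2-methoxy-6-pentylbenzoyl chloride | CCCCCc1cc(OCc2ccccc2)cc(OC)c1C(=O)Cl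
F2 | step 4 | potassium [4-(tert-butoxycarbonyl)-3-methoxy-5-pentylphenyl]trifluoroborate | [K+].CCCCCc1cc([B-](F)(F)F)cc(OC)c1C(=O)OC(C)(C)C
F3 | step 7 | 4-hydroxy-2-methoxy-6-pentylbenzoic acid | CCCCCc1cc(O)cc(OC)c1C(=O)O
F4 | step 9 | tert-butyl 4-[(4-hydroxy-2-methoxy-6-pentylbenzoyl)oxy]-2-methoxy-6-pentylbenzoate | CCCCCc1cc(OC(=O)c2c(CCCCC)cc(O)cc2OC)cc(OC)c1C(=O)OC(C)(C)C
A1 | alternative 1 | dibenzyl malonate | O=C(CC(=O)OCc1ccccc1)OCc1ccccc1
A2 | alternative 1 | (E)-non-3-en-2-one | CCCCC/C=C/C(C)=O
A3 | alternative 1 | benzyl trans-2-hydroxy-4-oxo-6-pentylcyclohex-2-ene-1-carboxylate (racemic, one enantiomer drawn) | CCCCC[C@@H]1CC(=O)C=C(O)[C@H]1C(=O)OCc1ccccc1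
A4 | alternative 2 | benzyl 4-hydroxy-2-methoxy-6-pentylbenzoate | CCCCCc1cc(O)cc(OC)c1C(=O)OCc1ccccc1
A5 | alternative 2 | benzyl 2-methoxy-4-(oct-2-ynoyloxy)-6-pentylbenzoate | CCCCCC#CC(=O)Oc1cc(OC)c(C(=O)OCc2ccccc2)c(CCCCC)c1
A6 | alternative 2 | 1,1-dimethoxy-3-(trimethylsilyloxy)buta-1,3-diene | COC(OC)=CC(=C)O[Si](C)(C)C
A7 | alternative 2 | benzyl 4-[(4-hydroxy-2-methoxy-6-pentylbenzoyl)oxy]-2-methoxy-6-pentylbenzoate | CCCCCc1cc(OC(=O)c2c(CCCCC)cc(O)cc2OC)cc(OC)c1C(=O)OCc1ccccc1
A8 | alternative 3 | 2,2-dimethyl-6-(2,4-dioxononyl)-4H-1,3-dioxin-4-one | CCCCCC(=O)CC(=O)CC1=CC(=O)OC(C)(C)O1
A9 | alternative 3 | 3,5,7-trioxododec-1-en-1-one (acylketene) | CCCCCC(=O)CC(=O)CC(=O)C=C=O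
A10 | alternative 3 | benzyl 2-methoxy-6-pentyl-4-[(3,5,7-trioxododecanoyl)oxy]benzoate | CCCCCC(=O)CC(=O)CC(=O)CC(=O)Oc1cc(OC)c(C(=O)OCc2ccccc2)c(CCCCC)c1
A11 | alternative 3 | benzyl 4-[(2,4-dihydroxy-6-pentylbenzoyl)oxy]-2-methoxy-6-pentylbenzoate | CCCCCc1cc(OC(=O)c2c(CCCCC)cc(O)cc2O)cc(OC)c1C(=O)OCc1ccccc1
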